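**Plan**

1. Cuts: (a) the eight O-protecting groups; (b) the C6–vinyl bond of the outer dihydrobenzofuran (Heck); (c) in the outer furan (on ring A) the pair O1–C7a and C3–C3a; (d) the styryl bond on ring B (Heck); (e) in the inner furan (on ring B) the same pair O1–C7a / C3–C3a. Each furan thus falls back to a trans-2,3-diaryloxirane plus one aryne.
2. Enabling feature: in both furans C3a lies between C7a–O1 and C4–OH of a resorcinol ring whose third substituent (C6) is meta to both. This is what 5-chloro-3-methoxybenzyne delivers when oxygen adds to the aryne carbon remote from OMe and carbon to the one beside it, so one o-silylaryl triflate builds ring A and ring B.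
3. Forward: pterostilbene triflate → oxirane → first aryne insertion (ring B furan) → Heck → oxirane → second aryne insertion (ring A furan, closed by C3a–C3) → demethylation/acetylation → Heck with the 2,4-dioxygenated styrene → one basic unmasking. Every alkene is epoxidised before an aryne step; the only alkene of the target is made last.
4. Stereochemistry: two Shi epoxidations with the same D-fructose-derived ketone fix C2 of each furan (its C–O bond is never broken); C3 is set in the ring closure under control of C2 (trans); the (E)-alkene comes from the Heck reaction.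
5. Helper: the 4-oxygen of each C2 aryl group is carried as a triflate. It decides which oxirane C–O bond ionises, shields the benzylic C2–O bond during BBr3 treatment, and leaves in the last step.

Key step: step 11

Assumption: the aryne-derived O-aryloxiranium betaine is taken to collapse on the face from which oxygen departs, so that a trans-oxirane gives the trans-2,3-diaryl ring.

**Route**

Step 1
Reactants: 1 3-chloro-5-methoxyphenol
Product: 2 3-chloro-5-methoxyphenyl N-isopropylcarbamate
Conditions: i-PrNCO (1.3 equiv), Et3N (0.2 equiv), CH2Cl2, rt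
Reagents that add atoms: isopropyl isocyanate, CC(C)N=C=O
Why: Base-catalysed addition of the phenol to the isocyanate (carbamoylation) should give the N-monoalkyl carbamate, a strong ortho-directing group that can later be removed without touching an aryl silane.

Step 2
Reactants: 2 3-chloro-5-methoxyphenyl N-isopropylcarbamate
Product: 6 5-chloro-3-methoxy-2-(trimethylsilyl)phenyl N-isopropylcarbamate, via N-silyl carbamate 3 (not isolated), via aryllithium 4 (not isolated), via C,N-bis-silyl carbamate 5 (not isolated)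
Conditions: TMSOTf (1.1 equiv), TMEDA, Et2O, 0 °C → rt; n-BuLi (1.5 equiv), TMEDA, −78 °C; TMSCl (3 equiv), −78 °C → rt; 1 M aq. HCl work-up
Reagents that add atoms: chlorotrimethylsilane, C[Si](C)(C)Cl
Why: After in-situ N-silylation the carbamate and the methoxy group should together direct n-BuLi to the carbon between the two oxygens (directed ortho-metalation; the C–Cl bond does not exchange at −78 °C and no lithium sits ortho to chlorine), and TMSCl traps the aryllithium.

Step 3
Reactants: 6 5-chloro-3-methoxy-2-(trimethylsilyl)phenyl N-isopropylcarbamate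
Product: 8 5-chloro-3-methoxy-2-(trimethylsilyl)phenyl trifluoromethanesulfonate, via silylphenoxide 7 (not isolated)
Conditions: DBU (1.5 equiv), Et2NH (1.3 equiv), MeCN, 40 °C; then PhNTf2 (1.5 equiv), rt
Reagents that add atoms: N-phenylbis(trifluoromethanesulfonimide), O=S(=O)(N(c1ccccc1)S(=O)(=O)C(F)(F)F)C(F)(F)F
Why: DBU should trigger E1cB loss of isopropyl isocyanate (scavenged by Et2NH), and the freed o-silylphenoxide is O-triflated in the same flask to give the o-silylaryl triflate aryne precursor.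

Step 4
Reactants: 9 pterostilbene, 4-[(E)-2-(3,5-dimethoxyphenyl)ethenyl]phenol
Product: 10 4-[(E)-2-(3,5-dimethoxyphenyl)ethenyl]phenyl trifluoromethanesulfonate
Conditions: PhNTf2 (1.2 equiv), Et3N (2 equiv), CH2Cl2, 0 °C → rt
Reagents that add atoms: N-phenylbis(trifluoromethanesulfonimide), O=S(=O)(N(c1ccccc1)S(=O)(=O)C(F)(F)F)C(F)(F)F
Why: O-Triflation of the only free phenol under mild base should proceed cleanly and turns the 4-oxyphenyl ring into the electron-poor ring needed later.

Step 5
Reactants: 10 4-[(E)-2-(3,5-dimethoxyphenyl)ethenyl]phenyl trifluoromethanesulfonate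
Product: 11 4-[(2R,3R)-3-(3,5-dimethoxyphenyl)oxiran-2-yl]phenyl trifluoromethanesulfonate
Conditions: Shi ketone (D-fructose-derived, 0.3 equiv), Oxone (2KHSO5·KHSO4·K2SO4), K2CO3, Bu4NHSO4 (cat.), MeCN/CH2(OMe)2, aq. Na2B4O7/Na2H2edta buffer (pH 10.5), 0 °C
Reagents that add atoms: potassium peroxymonosulfate (KHSO5), [K+].[O-]S(=O)(=O)OO
Why: Shi asymmetric epoxidation: the chiral dioxirane from the D-fructose-derived ketone transfers oxygen to trans-stilbenes through a spiro transition state on one face and should give the (R,R)-oxirane by reagent control, the triflate making the product stable to silica.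

Step 6
Reactants: 8 5-chloro-3-methoxy-2-(trimethylsilyl)phenyl trifluoromethanesulfonate; 11 4-[(2R,3R)-3-(3,5-dimethoxyphenyl)oxiran-2-yl]phenyl trifluoromethanesulfonate
Product: 15 4-[(2S,3S)-6-chloro-3-(3,5-dimethoxyphenyl)-4-methoxy-2,3-dihydro-1-benzofuran-2-yl]phenyl trifluoromethanesulfonate, via aryne 12 (not isolated), via oxiranium betaine 13 (not isolated), via open zwitterion 14 (not isolated)
Conditions: 11 (2 equiv), CsF (3 equiv), MeCN/toluene 1:3, 40 °C, 8 added over 6 h
Reagents that add atoms: none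
Why: Proposed new method: aryne 12, released from 8 by fluoride, should be attacked by the oxirane oxygen of 11 at the carbon remote from OMe (aryne distortion by the adjacent withdrawing methoxy group, which also stabilises the carbanion formed between the two oxygens), and betaine 13 should ionise at the oxirane carbon bearing the 3,5-dimethoxyphenyl ring and not at the triflate-deactivated one, zwitterion 14 collapsing on the face of the departing oxygen (5-endo-tet, hence SN1-like) to the trans ring with C2 retained and C3 controlled by C2; the closest known reaction type is the formal insertion of arynes into the benzylic C–O bond of monoaryl oxiranes.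

Step 7
Reactants: 16 4-hydroxybenzaldehyde
Product: 17 4-formylphenyl trifluoromethanesulfonate
Conditions: Tf2O (1.1 equiv), pyridine (2 equiv), CH2Cl2, 0 °C
Reagents that add atoms: trifluoromethanesulfonic anhydride, O=S(=O)(OS(=O)(=O)C(F)(F)F)C(F)(F)F
Why: O-Triflation of a phenol with the anhydride and pyridine is routine and the aldehyde is inert to it.

Step 8
Reactants: 17 4-formylphenyl trifluoromethanesulfonate
Product: 18 4-ethenylphenyl trifluoromethanesulfonate
Conditions: Ph3PCH3Br (1.2 equiv), NaN(SiMe3)2 (1.15 equiv), THF, 0 °C; then 17, −78 → 0 °C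
Reagents that add atoms: methyltriphenylphosphonium bromide, C[P+](c1ccccc1)(c1ccccc1)c1ccccc1.[Br-]
Why: Wittig methylenation: the non-stabilised ylide should add to the aldehyde far faster than it attacks the sulfonate at low temperature.

Step 9
Reactants: 15 4-[(2S,3S)-6-chloro-3-(3,5-dimethoxyphenyl)-4-methoxy-2,3-dihydro-1-benzofuran-2-yl]phenyl trifluoromethanesulfonate; 18 4-ethenylphenyl trifluoromethanesulfonate
Product: 19 4-[(E)-2-{(2S,3S)-3-(3,5-dimethoxyphenyl)-4-methoxy-2-[4-(trifluoromethanesulfonyloxy)phenyl]-2,3-dihydro-1-benzofuran-6-yl}ethenyl]phenyl trifluoromethanesulfonate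
Conditions: Pd2(dba)3 (2.5 mol %), [HP(t-Bu)3]BF4 (10 mol %), Cy2NMe (1.5 equiv), 18 (1.5 equiv), dioxane, 95 °C
Reagents that add atoms: none
Why: Heck reaction: the monoligated zerovalent palladium–P(t-Bu)3 species is known to insert into Ar–Cl in preference to Ar–OTf bonds, the chloride has no ortho substituent, and syn-insertion/β-hydride elimination should give the (E)-stilbene.

Step 10
Reactants: 19 4-[(E)-2-{(2S,3S)-3-(3,5-dimethoxyphenyl)-4-methoxy-2-[4-(trifluoromethanesulfonyloxy)phenyl]-2,3-dihydro-1-benzofuran-6-yl}ethenyl]phenyl trifluoromethanesulfonate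
Product: 20 4-[(2R,3R)-3-{(2S,3S)-3-(3,5-dimethoxyphenyl)-4-methoxy-2-[4-(trifluoromethanesulfonyloxy)phenyl]-2,3-dihydro-1-benzofuran-6-yl}oxiran-2-yl]phenyl trifluoromethanesulfonate
Conditions: Shi ketone (D-fructose-derived, 0.4 equiv), Oxone (2KHSO5·KHSO4·K2SO4), K2CO3, Bu4NHSO4 (cat.), MeCN/CH2(OMe)2, aq. Na2B4O7/Na2H2edta buffer (pH 10.5), 0 °C
Reagents that add atoms: potassium peroxymonosulfate (KHSO5), [K+].[O-]S(=O)(=O)OO
Why: Shi asymmetric epoxidation under reagent control should again give the (R,R)-oxirane, the existing stereocentres being remote from the alkene, and any minor isomer is now a diastereomer that chromatography can remove.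

Step 11
Reactants: 8 5-chloro-3-methoxy-2-(trimethylsilyl)phenyl trifluoromethanesulfonate; 20 4-[(2R,3R)-3-{(2S,3S)-3-(3,5-dimethoxyphenyl)-4-methoxy-2-[4-(trifluoromethanesulfonyloxy)phenyl]-2,3-dihydro-1-benzofuran-6-yl}oxiran-2-yl]phenyl trifluoromethanesulfonate
Product: 23 4-[(2S,3S)-6-chloro-3-{(2S,3S)-3-(3,5-dimethoxyphenyl)-4-methoxy-2-[4-(trifluoromethanesulfonyloxy)phenyl]-2,3-dihydro-1-benzofuran-6-yl}-4-methoxy-2,3-dihydro-1-benzofuran-2-yl]phenyl trifluoromethanesulfonate, via oxiranium betaine 21 (not isolated), via open zwitterion 22 (not isolated)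
Conditions: CsF (6 equiv), MeCN/toluene 1:3, 40 °C, 8 (3 equiv) added over 8 h
Reagents that add atoms: none
Why: Proposed new method: fluoride removes the silyl group of 8 and triflate leaves, releasing 5-chloro-3-methoxybenzyne (12, as in step 6), whose carbon remote from OMe is attacked by the oxirane oxygen of 20 (the withdrawing methoxy group beside the triple bond distorts the aryne toward attack at the far carbon and stabilises the carbanion that develops between the two oxygens), giving betaine 21. The O-aryloxiranium should then ionise at the oxirane carbon bearing ring B (a 3,5-dioxygenated, 4-alkylated aryl group, whereas the other carbon carries the deactivated 4-triflyloxyphenyl ring) to zwitterion 22, and the aryl carbanion captures the benzylic cation to form the C3a–C3 bond; the closest known reaction type is the formal insertion of arynes into the benzylic C–O bond of monoaryl oxiranes (Stevens-like collapse of aryne-derived oxonium betaines), here extended to a 2,3-diaryloxirane. The furan ring closes in a 5-endo-tet sense with respect to the breaking C–O bond, which excludes backside displacement and is why an ionising, front-side cation–carbanion recombination is invoked. C2 keeps the configuration installed by the Shi epoxidation because its C–O bond is never broken, and the new C3 centre is set under control of C2, collapse on the face from which oxygen departs and the preference for trans-2,3-diaryl substitution both pointing to (2S,3S). The step needs regioselectivity at the aryne (secured by C4–OMe next to the triple bond, the meta chlorine having little say), choice of the right oxirane C–O bond (secured by the triflate helper against the electron-richer ring B) and chemoselectivity for the oxirane oxygen (all other oxygens are aryl ether or sulfonate oxygens and no alkene is present). Slow addition of 8 keeps the aryne concentration low so that the hindered oxirane can compete with aryne self-reaction.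

Step 12
Reactants: 23 4-[(2S,3S)-6-chloro-3-{(2S,3S)-3-(3,5-dimethoxyphenyl)-4-methoxy-2-[4-(trifluoromethanesulfonyloxy)phenyl]-2,3-dihydro-1-benzofuran-6-yl}-4-methoxy-2,3-dihydro-1-benzofuran-2-yl]phenyl trifluoromethanesulfonate
Product: 25 tetraacetate of 23 in which the four methoxy groups are replaced by acetoxy groups, via tetraphenol 24 (not isolated)
Conditions: BBr3 (12 equiv), CH2Cl2, −78 → 0 °C; MeOH quench, evaporation; Ac2O, pyridine, DMAP (cat.), rt
Reagents that add atoms: acetic anhydride, CC(=O)OC(C)=O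
Why: Lewis-acid ether cleavage followed by O-acetylation: BBr3 should cleave the four aryl methyl ethers by bromide attack at methyl while the two benzylic C2–O bonds, flanked by triflate-deactivated aryl rings, resist ionisation, and no acid-sensitive stilbene is yet present.

Step 13
Reactants: 26 2,4-dihydroxybenzaldehyde
Product: 27 2,4-bis(tert-butyldimethylsilyloxy)benzaldehyde
Conditions: TBSCl (2.5 equiv), imidazole (5 equiv), DMF, rt
Reagents that add atoms: tert-butyldimethylsilyl chloride, CC(C)(C)[Si](C)(C)Cl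
Why: Imidazole-mediated O-silylation should protect both phenols, including the hydrogen-bonded ortho one, as base-labile aryl silyl ethers.

Step 14
Reactants: 27 2,4-bis(tert-butyldimethylsilyloxy)benzaldehyde
Product: 28 1-ethenyl-2,4-bis(tert-butyldimethylsilyloxy)benzene
Conditions: Ph3PCH3Br (1.2 equiv), NaN(SiMe3)2 (1.15 equiv), THF, 0 °C; then 27, −78 °C → rt
Reagents that add atoms: methyltriphenylphosphonium bromide, C[P+](c1ccccc1)(c1ccccc1)c1ccccc1.[Br-]
Why: Wittig methylenation of an electron-rich benzaldehyde is routine and aryl silyl ethers tolerate the salt-free ylide.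

Step 15
Reactants: 25 tetraacetate; 28 1-ethenyl-2,4-bis(tert-butyldimethylsilyloxy)benzene
Product: 29 fully protected target: 25 in which chlorine is replaced by the (E)-2-[2,4-bis(tert-butyldimethylsilyloxy)phenyl]ethenyl group
Conditions: Pd2(dba)3 (2.5 mol %), [HP(t-Bu)3]BF4 (10 mol %), Cy2NMe (1.5 equiv), 28 (1.5 equiv), dioxane, 95 °C
Reagents that add atoms: none
Why: Heck reaction with the same Ar–Cl over Ar–OTf selectivity as in step 9 should give the (E)-stilbene, aryl acetates and aryl silyl ethers being stable to the tertiary amine base.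

Step 16
Reactants: 29 fully protected target
Product: 30 CNP0186204.1, 4-[(E)-2-{(2S,3S)-3-[(2S,3S)-3-(3,5-dihydroxyphenyl)-4-hydroxy-2-(4-hydroxyphenyl)-2,3-dihydro-1-benzofuran-6-yl]-4-hydroxy-2-(4-hydroxyphenyl)-2,3-dihydro-1-benzofuran-6-yl}ethenyl]benzene-1,3-diol
Conditions: Et4NOH (aq., 24 equiv), dioxane, rt, argon; then aq. NH4Cl/1 M HCl to pH 5
Reagents that add atoms: none
Why: Hydroxide-mediated cleavage (attack at acetyl carbon, at silicon and at triflyl sulfur) should release all eight phenols at room temperature without acid, leaving the stilbene and both trans-dihydrobenzofurans untouched.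

**Compound list**

1 | 3-chloro-5-methoxyphenol | COc1cc(O)cc(Cl)c1 | starting material
2 | 3-chloro-5-methoxyphenyl N-isopropylcarbamate | COc1cc(Cl)cc(OC(=O)NC(C)C)c1 | intermediate
3 | 3-chloro-5-methoxyphenyl N-isopropyl-N-(trimethylsilyl)carbamate | COc1cc(Cl)cc(OC(=O)N(C(C)C)[Si](C)(C)C)c1 | intermediate (not isolated)
4 | {4-chloro-2-methoxy-6-[N-isopropyl-N-(trimethylsilyl)carbamoyloxy]phenyl}lithium | COc1cc(Cl)cc(OC(=O)N(C(C)C)[Si](C)(C)C)c1[Li] | intermediate (not isolated)
5 | 5-chloro-3-methoxy-2-(trimethylsilyl)phenyl N-isopropyl-N-(trimethylsilyl)carbamate | COc1cc(Cl)cc(OC(=O)N(C(C)C)[Si](C)(C)C)c1[Si](C)(C)C | intermediate (not isolated)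
6 | 5-chloro-3-methoxy-2-(trimethylsilyl)phenyl N-isopropylcarbamate | COc1cc(Cl)cc(OC(=O)NC(C)C)c1[Si](C)(C)C | intermediate
7 | 5-chloro-3-methoxy-2-(trimethylsilyl)phenol (present as its DBU-H phenoxide) | COc1cc(Cl)cc(O)c1[Si](C)(C)C | intermediate (not isolated)
8 | 5-chloro-3-methoxy-2-(trimethylsilyl)phenyl trifluoromethanesulfonate | COc1cc(Cl)cc(OS(=O)(=O)C(F)(F)F)c1[Si](C)(C)C | intermediate
9 | pterostilbene, 4-[(E)-2-(3,5-dimethoxyphenyl)ethenyl]phenol | COc1cc(/C=C/c2ccc(O)cc2)cc(OC)c1 | starting material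
10 | 4-[(E)-2-(3,5-dimethoxyphenyl)ethenyl]phenyl trifluoromethanesulfonate | COc1cc(/C=C/c2ccc(OS(=O)(=O)C(F)(F)F)cc2)cc(OC)c1 | intermediate
11 | 4-[(2R,3R)-3-(3,5-dimethoxyphenyl)oxiran-2-yl]phenyl trifluoromethanesulfonate | FC(F)(F)S(=O)(=O)Oc1ccc(cc1)[C@H]1O[C@@H]1c1cc(OC)cc(OC)c1 | intermediate
12 | 5-chloro-3-methoxybenzyne (5-chloro-3-methoxy-1,2-didehydrobenzene) | COC1=CC(Cl)=CC#C1 | intermediate (not isolated)
13 | O-aryl oxiranium betaine from 11 and 12 (carbanion between the oxonium-bearing and the methoxy-bearing carbons) | FC(F)(F)S(=O)(=O)Oc1ccc(cc1)[C@H]1[O+](C2=CC(Cl)=CC(OC)=[C-]2)[C@@H]1c1cc(OC)cc(OC)c1 | intermediate (not isolated)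
14 | ring-opened zwitterion from 13 (aryl carbanion, benzylic cation at the carbon bearing the dimethoxyphenyl ring) | FC(F)(F)S(=O)(=O)Oc1ccc(cc1)[C@@H](OC1=CC(Cl)=CC(OC)=[C-]1)[CH+]c1cc(OC)cc(OC)c1 | intermediate (not isolated)
15 | 4-[(2S,3S)-6-chloro-3-(3,5-dimethoxyphenyl)-4-methoxy-2,3-dihydro-1-benzofuran-2-yl]phenyl trifluoromethanesulfonate | Clc1cc(OC)c2c(c1)O[C@H](c1ccc(OS(=O)(=O)C(F)(F)F)cc1)[C@H]2c1cc(OC)cc(OC)c1 | intermediate
16 | 4-hydroxybenzaldehyde | O=Cc1ccc(O)cc1 | starting material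
17 | 4-formylphenyl trifluoromethanesulfonate | O=Cc1ccc(OS(=O)(=O)C(F)(F)F)cc1 | intermediate
18 | 4-ethenylphenyl trifluoromethanesulfonate | C=Cc1ccc(OS(=O)(=O)C(F)(F)F)cc1 | intermediate
19 | 4-[(E)-2-{(2S,3S)-3-(3,5-dimethoxyphenyl)-4-methoxy-2-[4-(trifluoromethanesulfonyloxy)phenyl]-2,3-dihydro-1-benzofuran-6-yl}ethenyl]phenyl trifluoromethanesulfonate | FC(F)(F)S(=O)(=O)Oc1ccc(/C=C/c2cc(OC)c3c(c2)O[C@H](c2ccc(OS(=O)(=O)C(F)(F)F)cc2)[C@H]3c2cc(OC)cc(OC)c2)cc1 | intermediate
20 | 4-[(2R,3R)-3-{(2S,3S)-3-(3,5-dimethoxyphenyl)-4-methoxy-2-[4-(trifluoromethanesulfonyloxy)phenyl]-2,3-dihydro-1-benzofuran-6-yl}oxiran-2-yl]phenyl trifluoromethanesulfonate | FC(F)(F)S(=O)(=O)Oc1ccc(cc1)[C@H]1O[C@@H]1c1cc(OC)c2c(c1)O[C@H](c1ccc(OS(=O)(=O)C(F)(F)F)cc1)[C@H]2c1cc(OC)cc(OC)c1 | intermediate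
21 | O-aryl oxiranium betaine from 20 and 12 | FC(F)(F)S(=O)(=O)Oc1ccc(cc1)[C@H]1[O+](C2=CC(Cl)=CC(OC)=[C-]2)[C@@H]1c1cc(OC)c2c(c1)O[C@H](c1ccc(OS(=O)(=O)C(F)(F)F)cc1)[C@H]2c1cc(OC)cc(OC)c1 | intermediate (not isolated)
22 | ring-opened zwitterion from 21 (aryl carbanion, benzylic cation at the carbon bearing ring B) | FC(F)(F)S(=O)(=O)Oc1ccc(cc1)[C@@H](OC1=CC(Cl)=CC(OC)=[C-]1)[CH+]c1cc(OC)c2c(c1)O[C@H](c1ccc(OS(=O)(=O)C(F)(F)F)cc1)[C@H]2c1cc(OC)cc(OC)c1 | intermediate (not isolated)
23 | 4-[(2S,3S)-6-chloro-3-{(2S,3S)-3-(3,5-dimethoxyphenyl)-4-methoxy-2-[4-(trifluoromethanesulfonyloxy)phenyl]-2,3-dihydro-1-benzofuran-6-yl}-4-methoxy-2,3-dihydro-1-benzofuran-2-yl]phenyl trifluoromethanesulfonate | FC(F)(F)S(=O)(=O)Oc1ccc([C@H]2Oc3cc(Cl)cc(OC)c3[C@@H]2c2cc(OC)c3c(c2)O[C@H](c2ccc(OS(=O)(=O)C(F)(F)F)cc2)[C@H]3c2cc(OC)cc(OC)c2)cc1 | intermediate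
24 | tetraphenol corresponding to 23 (four OMe replaced by OH) | FC(F)(F)S(=O)(=O)Oc1ccc([C@H]2Oc3cc(Cl)cc(O)c3[C@@H]2c2cc(O)c3c(c2)O[C@H](c2ccc(OS(=O)(=O)C(F)(F)F)cc2)[C@H]3c2cc(O)cc(O)c2)cc1 | intermediate (not isolated)
25 | tetraacetate corresponding to 23 (four OMe replaced by OAc; 2S,3S in both rings) | FC(F)(F)S(=O)(=O)Oc1ccc([C@H]2Oc3cc(Cl)cc(OC(C)=O)c3[C@@H]2c2cc(OC(C)=O)c3c(c2)O[C@H](c2ccc(OS(=O)(=O)C(F)(F)F)cc2)[C@H]3c2cc(OC(C)=O)cc(OC(C)=O)c2)cc1 | intermediate
26 | 2,4-dihydroxybenzaldehyde | O=Cc1ccc(O)cc1O | starting material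
27 | 2,4-bis(tert-butyldimethylsilyloxy)benzaldehyde | O=Cc1ccc(O[Si](C)(C)C(C)(C)C)cc1O[Si](C)(C)C(C)(C)C | intermediate
28 | 1-ethenyl-2,4-bis(tert-butyldimethylsilyloxy)benzene | C=Cc1ccc(O[Si](C)(C)C(C)(C)C)cc1O[Si](C)(C)C(C)(C)C | intermediate
29 | fully protected target (two OTf, four OAc, two OTBS; E-alkene; 2S,3S in both rings) | FC(F)(F)S(=O)(=O)Oc1ccc([C@H]2Oc3cc(/C=C/c4ccc(O[Si](C)(C)C(C)(C)C)cc4O[Si](C)(C)C(C)(C)C)cc(OC(C)=O)c3[C@@H]2c2cc(OC(C)=O)c3c(c2)O[C@H](c2ccc(OS(=O)(=O)C(F)(F)F)cc2)[C@H]3c2cc(OC(C)=O)cc(OC(C)=O)c2)cc1 | intermediate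
30 | CNP0186204.1 | Oc1ccc([C@H]2Oc3cc(/C=C/c4ccc(O)cc4O)cc(O)c3[C@@H]2c2cc(O)c3c(c2)O[C@H](c2ccc(O)cc2)[C@H]3c2cc(O)cc(O)c2)cc1 | target

**Count and risks**

Total: 16 steps. Longest linear sequence: 10 steps (1 → 2 → 6 → 8 → 15 → 19 → 20 → 23 → 25 → 29 → 30).

Risk 1, step 6 (labelled step). What may go wrong: the hindered, weakly nucleophilic oxirane oxygen may lose the aryne to fluoride, solvent or aryne self-reaction; the betaine may be intercepted or protonated before it collapses; and, because the electronic margin between the 3,5-dimethoxyphenyl carbon and the triflyloxyphenyl carbon is modest, the wrong oxirane C–O bond may ionise. Fallback (known chemistry, C–C bond first, ring closed through O1–C2): it sets out from stilbene 10 and phenol 1 and comes back at 15. Shi epoxidation of 10 with the mirror-image ketone (from L-fructose) would give 4-[(2S,3S)-3-(3,5-dimethoxyphenyl)oxiran-2-yl]phenyl trifluoromethanesulfonate F1. Phenol 1 with MOMCl and i-Pr2NEt would give 1-chloro-3-methoxy-5-(methoxymethoxy)benzene F2, which n-BuLi/TMEDA (THF, −78 → −40 °C) should metalate between the two oxygens to [4-chloro-2-methoxy-6-(methoxymethoxy)phenyl]lithium F3. With BF3·OEt2 at −78 °C, F3 should open F1 with inversion at the oxirane carbon bearing the dimethoxyphenyl ring to give (1R,2S)-2-[4-chloro-2-methoxy-6-(methoxymethoxy)phenyl]-2-(3,5-dimethoxyphenyl)-1-[4-(trifluoromethanesulfonyloxy)phenyl]ethanol F4. HCl in MeOH would remove the acetal to give (1R,2S)-2-(4-chloro-2-hydroxy-6-methoxyphenyl)-2-(3,5-dimethoxyphenyl)-1-[4-(trifluoromethanesulfonyloxy)phenyl]ethanol F5, and a Mitsunobu reaction (PPh3, DIAD) would close the furan with inversion at the carbinol carbon; the two inversions turn the (S,S)-oxirane into (2S,3S)-15.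

Risk 2, step 11 (labelled key step). What may go wrong: the same processes as in step 6 on a larger, more valuable oxirane, namely failure of aryne capture, interception of the betaine, ionisation at the wrong carbon or erosion of trans selectivity in the ring closure. Fallback (known chemistry, same logic one level up): it sets out from stilbene 19 and comes back at 23. Shi epoxidation of 19 with the mirror-image ketone would give the (2S,3S)-oxirane 4-[(2S,3S)-3-{(2S,3S)-3-(3,5-dimethoxyphenyl)-4-methoxy-2-[4-(trifluoromethanesulfonyloxy)phenyl]-2,3-dihydro-1-benzofuran-6-yl}oxiran-2-yl]phenyl trifluoromethanesulfonate F6. The aryllithium F3 (made from F2 as above) with BF3·OEt2 should open it with inversion at the carbon bearing ring B to give the (1R,2S)-configured 2-[4-chloro-2-methoxy-6-(methoxymethoxy)phenyl]-2-(benzofuran-6-yl)-1-[4-(trifluoromethanesulfonyloxy)phenyl]ethanol F7. HCl in MeOH would give the corresponding phenol-alcohol F8, and Mitsunobu cyclisation (PPh3, DIAD) with inversion would give 23; in this detour the ring is closed by the O1–C2 bond.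

Risk 3, step 9. What may go wrong: competing oxidative addition of palladium into the aryl triflate C–O bonds of 15 or 18 (oligomerisation of the styrene, loss of the helper) or sluggish insertion into the aryl chloride. Fallback (the competing electrophile is removed before the coupling): it sets out from 15 and comes back at 19. Et4NOH in dioxane would cleave the triflate to give (2S,3S)-6-chloro-3-(3,5-dimethoxyphenyl)-2-(4-hydroxyphenyl)-4-methoxy-2,3-dihydro-1-benzofuran F9. A Heck reaction of F9 with commercial 4-ethenylphenyl acetate (Pd2(dba)3, [HP(t-Bu)3]BF4, Cy2NMe, dioxane, 95 °C), now free of triflates, should give 4-[(E)-2-{(2S,3S)-3-(3,5-dimethoxyphenyl)-2-(4-hydroxyphenyl)-4-methoxy-2,3-dihydro-1-benzofuran-6-yl}ethenyl]phenyl acetate F10. K2CO3 in MeOH would give the bis-phenol 4-[(E)-2-{(2S,3S)-3-(3,5-dimethoxyphenyl)-2-(4-hydroxyphenyl)-4-methoxy-2,3-dihydro-1-benzofuran-6-yl}ethenyl]phenol F11, and PhNTf2/Et3N would triflate both phenols to give 19.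

**Further compounds**

F1 | step 6 | 4-[(2S,3S)-3-(3,5-dimethoxyphenyl)oxiran-2-yl]phenyl trifluoromethanesulfonate | FC(F)(F)S(=O)(=O)Oc1ccc(cc1)[C@@H]1O[C@H]1c1cc(OC)cc(OC)c1
F2 | step 6 | 1-chloro-3-methoxy-5-(methoxymethoxy)benzene | COCOc1cc(Cl)cc(OC)c1
F3 | step 6 | [4-chloro-2-methoxy-6-(methoxymethoxy)phenyl]lithium | COCOc1cc(Cl)cc(OC)c1[Li]
F4 | step 6 | (1R,2S)-2-[4-chloro-2-methoxy-6-(methoxymethoxy)phenyl]-2-(3,5-dimethoxyphenyl)-1-[4-(trifluoromethanesulfonyloxy)phenyl]ethanol | FC(F)(F)S(=O)(=O)Oc1ccc(cc1)[C@H](O)[C@@H](c1cc(OC)cc(OC)c1)c1c(OC)cc(Cl)cc1OCOC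
F5 | step 6 | (1R,2S)-2-(4-chloro-2-hydroxy-6-methoxyphenyl)-2-(3,5-dimethoxyphenyl)-1-[4-(trifluoromethanesulfonyloxy)phenyl]ethanol | FC(F)(F)S(=O)(=O)Oc1ccc(cc1)[C@H](O)[C@@H](c1cc(OC)cc(OC)c1)c1c(OC)cc(Cl)cc1O
F6 | step 11 | 4-[(2S,3S)-3-{(2S,3S)-3-(3,5-dimethoxyphenyl)-4-methoxy-2-[4-(trifluoromethanesulfonyloxy)phenyl]-2,3-dihydro-1-benzofuran-6-yl}oxiran-2-yl]phenyl trifluoromethanesulfonate | FC(F)(F)S(=O)(=O)Oc1ccc(cc1)[C@@H]1O[C@H]1c1cc(OC)c2c(c1)O[C@H](c1ccc(OS(=O)(=O)C(F)(F)F)cc1)[C@H]2c1cc(OC)cc(OC)c1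
F7 | step 11 | (1R,2S)-2-[4-chloro-2-methoxy-6-(methoxymethoxy)phenyl]-2-{(2S,3S)-3-(3,5-dimethoxyphenyl)-4-methoxy-2-[4-(trifluoromethanesulfonyloxy)phenyl]-2,3-dihydro-1-benzofuran-6-yl}-1-[4-(trifluoromethanesulfonyloxy)phenyl]ethanol | FC(F)(F)S(=O)(=O)Oc1ccc(cc1)[C@H](O)[C@@H](c1cc(OC)c2c(c1)O[C@H](c1ccc(OS(=O)(=O)C(F)(F)F)cc1)[C@H]2c1cc(OC)cc(OC)c1)c1c(OC)cc(Cl)cc1OCOC
F8 | step 11 | (1R,2S)-2-(4-chloro-2-hydroxy-6-methoxyphenyl)-2-{(2S,3S)-3-(3,5-dimethoxyphenyl)-4-methoxy-2-[4-(trifluoromethanesulfonyloxy)phenyl]-2,3-dihydro-1-benzofuran-6-yl}-1-[4-(trifluoromethanesulfonyloxy)phenyl]ethanol | FC(F)(F)S(=O)(=O)Oc1ccc(cc1)[C@H](O)[C@@H](c1cc(OC)c2c(c1)O[C@H](c1ccc(OS(=O)(=O)C(F)(F)F)cc1)[C@H]2c1cc(OC)cc(OC)c1)c1c(OC)cc(Cl)cc1O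
F9 | step 9 | (2S,3S)-6-chloro-3-(3,5-dimethoxyphenyl)-2-(4-hydroxyphenyl)-4-methoxy-2,3-dihydro-1-benzofuran | Clc1cc(OC)c2c(c1)O[C@H](c1ccc(O)cc1)[C@H]2c1cc(OC)cc(OC)c1
F10 | step 9 | 4-[(E)-2-{(2S,3S)-3-(3,5-dimethoxyphenyl)-2-(4-hydroxyphenyl)-4-methoxy-2,3-dihydro-1-benzofuran-6-yl}ethenyl]phenyl acetate | CC(=O)Oc1ccc(/C=C/c2cc(OC)c3c(c2)O[C@H](c2ccc(O)cc2)[C@H]3c2cc(OC)cc(OC)c2)cc1
F11 | step 9 | 4-[(E)-2-{(2S,3S)-3-(3,5-dimethoxyphenyl)-2-(4-hydroxyphenyl)-4-methoxy-2,3-dihydro-1-benzofuran-6-yl}ethenyl]phenol | Oc1ccc(/C=C/c2cc(OC)c3c(c2)O[C@H](c2ccc(O)cc2)[C@H]3c2cc(OC)cc(OC)c2)cc1
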